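Everything rests on opening the dihydrofuran ring that fuses the arene to ring A: arene carbon C6' is joined through the ether oxygen to quaternary C10, and its neighbour C5' is bonded directly to C1. Two adjacent aryl bonds of this kind are the footprint of an aryne inserted between the oxygen of a C10 hydroxyl and the carbonyl carbon of a C1 ketone. In one operation the aryne from silyl triflate 18 should accept the C10 alkoxide of ketol 11 and close onto C1, forming both bonds, the ring and the C1 centre. The precursor is the C10-hydroxy C1-ketone of the cyclopropane-fused decalin, with C8 held as a dioxolane and C9 still CH2.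

Key step: step 12

Remarks on the chemistry
- Numbering: aristolane numbering for the terpenoid (ring A = C1–C5, C10; ring B = C5–C10; C11 = CMe2 bridging C6 and C7; methyls on C4 and C5). α is the face carrying the C4 and C5 methyls; β is the opposite face, on which C11 lies. Arene positions are primed: C1' acyl-bearing, C2' OH/OMOM, C3' H, C4' OMe, C5' bonded to C1, C6' bonded to the ether oxygen.
- Ligand: in step 1 the phosphoramidite antipode that gives the 3R ketone is meant. Enantiomeric purity can be raised by crystallising 8.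
- Order after the key step: the C1 hydroxyl is removed and the chalcone is built while C8 is still a ketal. A free C8 ketone with C9–H is a β-aryloxy ketone that base could open by elimination, so it is unveiled only for the C9 oxidation.

Step 1
Reactants: 1 2-methylcyclohex-2-en-1-one
Product: 2 (3R)-2,3-dimethylcyclohexan-1-one (C2 epimers)
Conditions: Me3Al, copper thiophene-2-carboxylate Cu(O2CC4H3S) (2 mol%), BINOL N,N-bis(1-phenylethyl)phosphoramidite (4 mol%; all-like diastereomer, of the handedness that leads to the 3R product), Et2O, −30 °C; aq. NH4Cl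
Reagents that add atoms: trimethylaluminium, C[Al](C)C
Why: Copper-catalysed asymmetric conjugate addition of a methylaluminium reagent to a cyclic enone; the chiral copper–phosphoramidite complex selects the enone face and fixes C3 (later C4), while C2 is re-formed in step 2.

Step 2
Reactants: 2 (3R)-2,3-dimethylcyclohexan-1-one; 3 but-3-en-2-one
Product: 6 (4aS,5R)-4a,5-dimethyl-4,4a,5,6,7,8-hexahydronaphthalen-2(3H)-one, via Michael diketone 4 (not isolated), via aldol ketol 5 (not isolated)
Conditions: KOH (0.3 equiv), EtOH, −10 → 25 °C; then KOH, EtOH, reflux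
Reagents that add atoms: none
Why: Robinson annulation (Michael addition of the more substituted enolate, aldol closure, dehydration); the enone should add to the enolate face anti to the C3 methyl, placing the new quaternary methyl cis to it (C5 of the target).

Step 3
Reactants: 6 (4aS,5R)-4a,5-dimethyl-4,4a,5,6,7,8-hexahydronaphthalen-2(3H)-one
Product: 7 (4aR,5R)-4a,5-dimethyl-5,6,7,8-tetrahydronaphthalen-2(4aH)-one
Conditions: DDQ, 1,4-dioxane, reflux
Reagents that add atoms: none
Why: DDQ dehydrogenation of a 4a-substituted octalone under neutral conditions goes through the cross-conjugated dienol and gives the cross-conjugated dienone (new C6=C7 bond); no stereocentre is touched, and the C4a label changes only through CIP priorities.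

Step 4
Reactants: 7 (4aR,5R)-4a,5-dimethyl-5,6,7,8-tetrahydronaphthalen-2(4aH)-one
Product: 8 (−)-aristolone (aristol-9-en-8-one)
Conditions: isopropyldiphenylsulfonium tetrafluoroborate, LDA, DME, −78 °C; then 7, −78 → −20 °C
Reagents that add atoms: isopropyldiphenylsulfonium tetrafluoroborate, CC(C)[S+](c1ccccc1)c1ccccc1.F[B-](F)(F)F
Why: Corey–Chaykovsky-type cyclopropanation (conjugate addition of the sulfonium isopropylide, then ring closure with loss of Ph2S) at the disubstituted C6=C7 bond, not at the fully substituted C10; the ylide should attack C6 anti to the C5 methyl, so the necessarily cis-fused cyclopropane lies on the β face (sets C6 and C7).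

Step 5
Reactants: 8 (−)-aristolone
Product: 9 8,8-(ethylenedioxy)aristol-1(10)-ene
Conditions: HOCH2CH2OH, p-TsOH·H2O (cat.), benzene, reflux (Dean–Stark)
Reagents that add atoms: ethylene glycol, OCCO
Why: Thermodynamic acid-catalysed ketalisation of a conjugated enone moves the double bond out of conjugation, as with steroidal 4-en-3-ones; the only γ-hydrogens are on C1, so the alkene settles at C1=C10, and the non-nucleophilic acid should leave the cyclopropane intact.

Step 6
Reactants: 9 8,8-(ethylenedioxy)aristol-1(10)-ene
Product: 10 8,8-(ethylenedioxy)aristolane-1α,10α-diol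
Conditions: OsO4 (5 mol%), NMO, acetone/H2O, 25 °C; aq. Na2SO3
Reagents that add atoms: osmium tetroxide, O=[Os](=O)(=O)=O (re-formed from N-methylmorpholine N-oxide, C[N+]1([O-])CCOCC1, and water, O)
Why: Osmium tetroxide syn-dihydroxylation; the endo methyl of the β cyclopropane sits over C9/C10 of ring B and should block that face more than the C5 methyl blocks the other, so both oxygens should enter on the α face, setting C10 (oxygen cis to the C5 methyl) and C1.

Step 7
Reactants: 10 8,8-(ethylenedioxy)aristolane-1α,10α-diol
Product: 11 8,8-(ethylenedioxy)-10α-hydroxyaristolan-1-one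
Conditions: IBX, DMSO, 25 °C
Reagents that add atoms: none
Why: IBX oxidises the secondary carbinol of a secondary/tertiary 1,2-diol to the α-hydroxy ketone without glycol cleavage; the tertiary C10 hydroxyl cannot be oxidised and keeps its configuration.

Step 8
Reactants: 12 1-(2,6-dihydroxy-4-methoxyphenyl)ethan-1-one
Product: 13 1-[2-hydroxy-4-methoxy-6-(methoxymethoxy)phenyl]ethan-1-one
Conditions: MOMCl (1.1 equiv), i-Pr2NEt, CH2Cl2, 0 → 25 °C
Reagents that add atoms: chloromethyl methyl ether, COCCl
Why: O-alkylation of a phenol; once one hydroxyl is capped the other is held in a hydrogen bond to the carbonyl and reacts far more slowly, so mono-protection should dominate.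

Step 9
Reactants: 13 1-[2-hydroxy-4-methoxy-6-(methoxymethoxy)phenyl]ethan-1-one
Product: 14 1-[3-bromo-2-hydroxy-4-methoxy-6-(methoxymethoxy)phenyl]ethan-1-one
Conditions: NBS, i-Pr2NH (cat.), CH2Cl2, 0 °C
Reagents that add atoms: N-bromosuccinimide, O=C1CCC(=O)N1Br
Why: Electrophilic aromatic bromination; amine-mediated NBS bromination is ortho-selective for phenols, so bromine should enter C5' next to the free hydroxyl and not the position flanked by the two ethers.

Step 10
Reactants: 14 1-[3-bromo-2-hydroxy-4-methoxy-6-(methoxymethoxy)phenyl]ethan-1-one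
Product: 17 1-[2-hydroxy-4-methoxy-6-(methoxymethoxy)-3-(trimethylsilyl)phenyl]ethan-1-one, via bis-silyl ether 15 (not isolated), via C-silyl enol ether 16 (not isolated)
Conditions: TMSOTf (2.3 equiv), Et3N, CH2Cl2, 0 °C; salts removed (pentane); n-BuLi, THF, −78 °C; aq. NH4Cl; K2CO3, MeOH, 0 °C
Reagents that add atoms: trimethylsilyl triflate, C[Si](C)(C)OS(=O)(=O)C(F)(F)F
Why: Silylation caps the phenol and masks the ketone as its silyl enol ether, so bromine–lithium exchange is followed only by the 1,3 O→C silyl shift (retro-Brook rearrangement) to C5'; mild methanolysis then returns the ketone and leaves the aryl–silicon bond.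

Step 11
Reactants: 17 1-[2-hydroxy-4-methoxy-6-(methoxymethoxy)-3-(trimethylsilyl)phenyl]ethan-1-one
Product: 18 2-acetyl-5-methoxy-3-(methoxymethoxy)-6-(trimethylsilyl)phenyl trifluoromethanesulfonate
Conditions: Tf2O, pyridine, CH2Cl2, 0 °C
Reagents that add atoms: triflic anhydride, O=S(=O)(OS(=O)(=O)C(F)(F)F)C(F)(F)F
Why: O-sulfonylation of the phenol gives the ortho-silylaryl triflate; the ketone and both ethers are inert to the reagent.

Step 12
Reactants: 11 8,8-(ethylenedioxy)-10α-hydroxyaristolan-1-one; 18 2-acetyl-5-methoxy-3-(methoxymethoxy)-6-(trimethylsilyl)phenyl trifluoromethanesulfonate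
Product: 20 cis-fused 1β-hydroxy dihydrobenzofuran ketal, via aryne 19 (not isolated)
Conditions: CsF (4 equiv), 18-crown-6 (0.5 equiv), THF, 25 → 50 °C, slow addition of 18 (1.8 equiv)
Reagents that add atoms: none
Why: Proposed new method: fluoride removes the trimethylsilyl group of 18 and triflate leaves to give aryne 19; the caesium alkoxide of the C10 hydroxyl (acidified by the neighbouring C1 carbonyl and regenerated by the product alkoxide) adds to aryne carbon C6', and the resulting C5' aryl anion adds to the C1 carbonyl. The closest known reaction type is the aryne annulation of ortho-hydroxyaryl ketones and esters (O-arylation, then capture of the aryl anion by the carbonyl), together with aryne O–H insertion of alcohols; a tertiary α-ketol has not been used in this way. The dihydrofuran ring closes by 5-exo-trig addition of the aryl anion to the C1 carbonyl. The new C1 centre is fixed by the two-atom O–aryl tether, which reaches only the carbonyl face syn to the C10 oxygen, so the ring is cis-fused with the C1 hydroxyl β; C10 is not touched. The step needs alkoxide attack at C6' and not C5': the inductively withdrawing methoxy group on C4' distorts the aryne so that the remote carbon C6' is the electrophilic one and the anion develops next to oxygen, an effect expected to outweigh that of the acetyl group. It also needs O-arylation over C-arylation and ring closure over protonation, which the much higher acidity of the ketol O–H than of the C2 and acetyl C–H bonds, the C8 dioxolane (no ring B enolate, no β-elimination) and the aprotic medium should secure.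

Step 13
Reactants: 20 cis-fused 1β-hydroxy dihydrobenzofuran ketal
Product: 21 cis-fused 1β-H dihydrobenzofuran ketal
Conditions: Et3SiH (5 equiv), CF3CO2H (3 equiv), CH2Cl2, −40 → −20 °C; cold aq. NaHCO3
Reagents that add atoms: none
Why: Ionic hydrogenation of a tertiary benzylic alcohol: acid ionises C1 to a cation stabilised by two ortho oxygens and one para oxygen, and triethylsilane can deliver hydride only to the face that keeps the five-membered ring cis-fused (H β); low temperature and limited acid should spare the dioxolane, the MOM ether and the aryl ketone.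

Step 14
Reactants: 21 cis-fused 1β-H dihydrobenzofuran ketal; 22 4-methoxybenzaldehyde
Product: 24 MOM-protected chalcone ketal, via aldol adduct 23 (not isolated)
Conditions: KOH (50% aq.), EtOH, 25 °C
Reagents that add atoms: none
Why: Claisen–Schmidt condensation (aldol addition of the aryl methyl ketone enolate, then E1cB dehydration) gives the E-enone under thermodynamic control; with C8 still a ketal there is no second enolisable ketone and no β-aryloxy ketone for base to open.

Step 15
Reactants: 24 MOM-protected chalcone ketal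
Product: 25 MOM-protected chalcone C8 ketone
Conditions: PPTS, acetone/H2O (10:1), 55 °C
Reagents that add atoms: water, O
Why: Mild acid-catalysed hydrolysis of the dioxolane (oxocarbenium ion stabilised by the adjacent cyclopropane) under conditions that aryl MOM ethers should tolerate.

Step 16
Reactants: 25 MOM-protected chalcone C8 ketone
Product: 26 MOM-protected 8,9-dione
Conditions: SeO2, 1,4-dioxane/H2O (30:1), 90 °C
Reagents that add atoms: selenium dioxide, O=[Se]=O
Why: Riley oxidation of an α-methylene ketone to the 1,2-dione: the C8 ketone can enolise only toward C9 (C7 is a cyclopropane carbon), C10 is quaternary so dehydrogenation cannot compete, the chalcone ketone has no α-hydrogen, and the MOM ether prevents oxidative cyclisation of the chalcone.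

Step 17
Reactants: 26 MOM-protected 8,9-dione
Product: 27 CNP0121765.1 (target)
Conditions: CF3CO2H, CH2Cl2, 0 °C; aq. NaHCO3
Reagents that add atoms: none
Why: Acidolysis of the aryl methoxymethyl ether, assisted by the ortho carbonyl; a non-nucleophilic acid at low temperature should avoid both homoconjugate opening of the cyclopropyl diketone and flavanone formation.

Compound list
1 | 2-methylcyclohex-2-en-1-one | CC1=CCCCC1=O | starting material
2 | (3R)-2,3-dimethylcyclohexan-1-one (C2 epimers) | C[C@@H]1CCCC(=O)C1C | intermediate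
3 | but-3-en-2-one | CC(=O)C=C | starting material
4 | (2S,3R)-2,3-dimethyl-2-(3-oxobutyl)cyclohexan-1-one | CC(=O)CC[C@@]1(C)[C@H](C)CCCC1=O | intermediate
5 | (4aS,5R)-8a-hydroxy-4a,5-dimethyloctahydronaphthalen-2(1H)-one (C8a epimers) | C[C@@H]1CCCC2(O)CC(=O)CC[C@@]12C | intermediate
6 | (4aS,5R)-4a,5-dimethyl-4,4a,5,6,7,8-hexahydronaphthalen-2(3H)-one (methyls cis) | C[C@@H]1CCCC2=CC(=O)CC[C@@]12C | intermediate
7 | (4aR,5R)-4a,5-dimethyl-5,6,7,8-tetrahydronaphthalen-2(4aH)-one (cross-conjugated dienone, methyls cis) | C[C@@H]1CCCC2=CC(=O)C=C[C@@]12C | intermediate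
8 | (−)-aristolone, aristol-9-en-8-one, (1aR,7R,7aR,7bS); C4/C5 methyls α, cyclopropane β | C[C@@H]1CCCC2=CC(=O)[C@@H]3[C@H]([C@@]12C)C3(C)C | intermediate
9 | 8,8-(ethylenedioxy)aristol-1(10)-ene | C[C@@H]1CCC=C2CC3(OCCO3)[C@@H]4[C@H]([C@@]12C)C4(C)C | intermediate
10 | 8,8-(ethylenedioxy)aristolane-1α,10α-diol | O[C@]12CC3(OCCO3)[C@@H]4[C@@H](C4(C)C)[C@@]1(C)[C@H](C)CC[C@@H]2O | intermediate
11 | 8,8-(ethylenedioxy)-10α-hydroxyaristolan-1-one (hydroxyl cis to the C5 methyl, trans to the cyclopropane) | O[C@]12CC3(OCCO3)[C@@H]4[C@@H](C4(C)C)[C@@]1(C)[C@H](C)CCC2=O | intermediate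
12 | 1-(2,6-dihydroxy-4-methoxyphenyl)ethan-1-one | CC(=O)c1c(O)cc(OC)cc1O | starting material
13 | 1-[2-hydroxy-4-methoxy-6-(methoxymethoxy)phenyl]ethan-1-one | CC(=O)c1c(OCOC)cc(OC)cc1O | intermediate
14 | 1-[3-bromo-2-hydroxy-4-methoxy-6-(methoxymethoxy)phenyl]ethan-1-one | CC(=O)c1c(OCOC)cc(OC)c(Br)c1O | intermediate
15 | {2-bromo-3-methoxy-5-(methoxymethoxy)-6-[1-(trimethylsilyloxy)vinyl]phenoxy}trimethylsilane | C=C(O[Si](C)(C)C)c1c(OCOC)cc(OC)c(Br)c1O[Si](C)(C)C | intermediate
16 | 3-methoxy-5-(methoxymethoxy)-2-(trimethylsilyl)-6-[1-(trimethylsilyloxy)vinyl]phenol | C=C(O[Si](C)(C)C)c1c(OCOC)cc(OC)c([Si](C)(C)C)c1O | intermediate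
17 | 1-[2-hydroxy-4-methoxy-6-(methoxymethoxy)-3-(trimethylsilyl)phenyl]ethan-1-one | CC(=O)c1c(OCOC)cc(OC)c([Si](C)(C)C)c1O | intermediate
18 | 2-acetyl-5-methoxy-3-(methoxymethoxy)-6-(trimethylsilyl)phenyl trifluoromethanesulfonate | CC(=O)c1c(OCOC)cc(OC)c([Si](C)(C)C)c1OS(=O)(=O)C(F)(F)F | intermediate
19 | aryne with the formal triple bond between C5' and C6' (1'-acetyl, 2'-OMOM, 4'-OMe) | CC(=O)C1=C(OCOC)C=C(OC)C#C1 | intermediate
20 | 8,8-(ethylenedioxy)aristolane fused to the arene as a cis 2,3-dihydrobenzofuran: C10–O–C6' α, C1–C5' α, C1–OH β; arene 1'-acetyl, 2'-OMOM, 4'-OMe | CC(=O)c1c(OCOC)cc(OC)c2c1O[C@]13CC4(OCCO4)[C@@H]5[C@@H](C5(C)C)[C@@]1(C)[C@H](C)CC[C@]23O | intermediate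
21 | as 20 with H in place of the C1 hydroxyl (C1–H β) | CC(=O)c1c(OCOC)cc(OC)c2c1O[C@]13CC4(OCCO4)[C@@H]5[C@@H](C5(C)C)[C@@]1(C)[C@H](C)CC[C@H]23 | intermediate
22 | 4-methoxybenzaldehyde | COc1ccc(C=O)cc1 | starting material
23 | β-hydroxy ketone from 21 and 22 (carbinol epimers) | COc1ccc(C(O)CC(=O)c2c(OCOC)cc(OC)c3c2O[C@]24CC5(OCCO5)[C@@H]6[C@@H](C6(C)C)[C@@]2(C)[C@H](C)CC[C@H]34)cc1 | intermediate
24 | (E)-4-methoxychalcone of 21 (C8 dioxolane, 2'-OMOM) | COc1ccc(/C=C/C(=O)c2c(OCOC)cc(OC)c3c2O[C@]24CC5(OCCO5)[C@@H]6[C@@H](C6(C)C)[C@@]2(C)[C@H](C)CC[C@H]34)cc1 | intermediate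
25 | as 24 with a C8 ketone (C9 CH2, 2'-OMOM) | COc1ccc(/C=C/C(=O)c2c(OCOC)cc(OC)c3c2O[C@]24CC(=O)[C@@H]5[C@@H](C5(C)C)[C@@]2(C)[C@H](C)CC[C@H]34)cc1 | intermediate
26 | as 25 with the 8,9-dione (2'-OMOM) | COc1ccc(/C=C/C(=O)c2c(OCOC)cc(OC)c3c2O[C@]24C(=O)C(=O)[C@@H]5[C@@H](C5(C)C)[C@@]2(C)[C@H](C)CC[C@H]34)cc1 | intermediate
27 | CNP0121765.1: 8,9-dione with free 2'-hydroxyl, (E)-chalcone, C10–O α, C1–H β, C4/C5 methyls α, cyclopropane β | COc1ccc(/C=C/C(=O)c2c(O)cc(OC)c3c2O[C@]24C(=O)C(=O)[C@@H]5[C@@H](C5(C)C)[C@@]2(C)[C@H](C)CC[C@H]34)cc1 | target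

Total step count: 17. Longest linear sequence: 13 steps (steps 1–7 and 12–17); the arene branch is steps 8–11.

Steps most likely to fail

1. Step 12. The hindered tertiary alkoxide may add to the aryne too slowly, so that the aryne is consumed by fluoride, by the product alkoxide or by self-reaction; addition may also occur at C5', or the aryl anion may be protonated before it closes onto C1. The fallback uses known chemistry, the palladium-catalysed heteroannulation of 1,3-dienes with ortho-halophenols. It sets out from aristolone 8 and bromophenol 14 and comes back at 21. Soft enolisation of 8 (TBSOTf, Et3N, CH2Cl2, 0 °C) removes a γ-hydrogen from C1 and should give 8-(tert-butyldimethylsilyloxy)aristola-1(10),8-diene F1. Heating F1 with 14 (Pd(OAc)2, tri-tert-butylphosphonium tetrafluoroborate, K2CO3, DMF, 90 °C) should add the aryl–palladium species syn to the diene terminus C1 on the α face and then form the C10–O bond from the π-allyl complex on the same face, giving the cis-fused dihydrobenzofuran silyl enol ether F2. Ethylene glycol with PPTS in benzene then converts the enol ether into the dioxolane 21. Steps 5–7 and 10–13 are bypassed.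

2. Step 6. Osmylation may take the β face (anti to the C5 methyl) or show poor facial selectivity, which would give the C10 epimer of the ketol.

3. Step 16. At 90 °C the oxidation may stall, the β-aryloxy ketone may lose the aryloxy group through its enol (opening the dihydrofuran), or the MOM ether may be lost and the chalcone then cyclise oxidatively. The fallback sets out from 25 and comes back at 26 through a low-temperature Rubottom sequence. Soft enolisation (TMSOTf, Et3N, CH2Cl2, −20 °C), possible only toward C9, gives the 8-trimethylsilyloxy-8-ene F3. Rubottom oxidation (mCPBA, NaHCO3, CH2Cl2, −20 °C; then citric acid, MeOH) gives the 9-hydroxy-8-ketone F4. Dess–Martin periodinane in CH2Cl2 oxidises F4 to the dione 26.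

Further compounds
F1 | step 12 | 8-(tert-butyldimethylsilyloxy)aristola-1(10),8-diene | C[C@@H]1CCC=C2C=C(O[Si](C)(C)C(C)(C)C)[C@@H]3[C@H]([C@@]12C)C3(C)C
F2 | step 12 | cis-fused dihydrobenzofuran with C8 tert-butyldimethylsilyl enol ether (C8=C9), C1–H β, 1'-acetyl, 2'-OMOM, 4'-OMe | CC(=O)c1c(OCOC)cc(OC)c2c1O[C@]13C=C(O[Si](C)(C)C(C)(C)C)[C@@H]4[C@@H](C4(C)C)[C@@]1(C)[C@H](C)CC[C@H]23
F3 | step 16 | trimethylsilyl enol ether of 25 (C8=C9, 8-OSiMe3) | COc1ccc(/C=C/C(=O)c2c(OCOC)cc(OC)c3c2O[C@]24C=C(O[Si](C)(C)C)[C@@H]5[C@@H](C5(C)C)[C@@]2(C)[C@H](C)CC[C@H]34)cc1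
F4 | step 16 | 9-hydroxy-8-ketone of 25 (C9 epimers) | COc1ccc(/C=C/C(=O)c2c(OCOC)cc(OC)c3c2O[C@]24C(O)C(=O)[C@@H]5[C@@H](C5(C)C)[C@@]2(C)[C@H](C)CC[C@H]34)cc1
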